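**Plan**

1. Locants (germacrane): C1 and C3 are the two AcO–CH carbons, C4(Me)=C5 the Z-alkene, C6 the lactone O–CH, C7=C11 the butenolide C=C, C12 the lactone C=O, C13 the CH2OH carbon, C8/C9 the CH2CH2 link, C10=C14 the exocyclic methylene.
2. Cuts: C6–C7 together with the lactone O6–C12 bond (last), then C2–C3 (aldol) and C1–H (directed reduction), C10=C14 (ketone methylenation), C7–C11 (ester aldol, then enol triflate) and C4=C5 (Z-olefination).
3. Forward: an east chain C1/C2/C7–C14 (keto enol triflate 12) and a west (Z)-enal C3–C6 (17) are joined at C2–C3; the anti-1,3-diol is set and acetylated; C6 is raised to the aldehyde; one nickel/chromium step closes the ten-membered ring and, through the cis ester, the butenolide; removal of the 4-methoxybenzyl group ends the route.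
4. Enabling feature: the butenolide ring itself. C7 is the β-carbon of the tetrasubstituted C7=C11 enoate with the C12 carbonyl cis to it, and C6 is an allylic O–CH on the Z-C4=C5 bond. So C7 can be an alkenylchromium, C6 a (Z)-enal carbon, and the alkoxide formed at O6 is trapped by C12; carbocycle and lactone arise in the same step.
5. Stereochemistry: C3 from the Ipc2BCl aldol (reagent control); C1 from hydroxyl-directed 1,3-anti reduction; C6 in the ring closure (chiral sulfonamide ligand on chromium); C4=C5 from Still–Gennari olefination; C7=C11 from the chelated enolate, then locked by the lactone.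

Key step: step 15

Abbreviations: PMB = 4-methoxybenzyl; TBS = tert-butyldimethylsilyl; Tf = trifluoromethanesulfonyl; Ipc = isopinocampheyl (from (−)-α-pinene); L* = N-{2-[(4S)-4-isopropyl-4,5-dihydro-1,3-oxazol-2-yl]-6-methylphenyl}methanesulfonamide.

Assumption: the facial sense of the two chiral reagents (Si-face addition with (+)-Ipc2BCl in step 10, Si-face delivery by the L*–chromium complex in step 15) is to be confirmed on enal 17 as a model; the antipodal reagent is taken if the sense is opposite.

**Route**

Step 1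
Reactants: 1 4-methoxybenzyl alcohol; 2 methyl acrylate
Product: 3 methyl 3-[(4-methoxybenzyl)oxy]propanoate
Conditions: NaH (5 mol %), THF, 0 °C to rt
Reagents that add atoms: none
Why: Base-catalysed oxa-Michael addition of the alkoxide of 1 to the acrylate, the catalytic alkoxide being regenerated by proton transfer, so that no stereocentre and no by-product arise.

Step 2
Reactants: 4 1-methylcyclopentene
Product: 6 5-oxohexanal, via secondary ozonide 5 (not isolated)
Conditions: O3, CH2Cl2, −78 °C; then PPh3, −78 °C to rt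
Reagents that add atoms: ozone, [O-][O+]=O
Why: Ozonolysis (Criegee mechanism) with reductive work-up opens the ring to the keto aldehyde that carries C2, C1, C10, C9, C8 and C7 in that order.

Step 3
Reactants: 3 methyl 3-[(4-methoxybenzyl)oxy]propanoate; 6 5-oxohexanal
Product: 8 methyl 3-hydroxy-2-{[(4-methoxybenzyl)oxy]methyl}-7-oxooctanoate (diastereomer mixture), via lithium enolate 7 (not isolated)
Conditions: LiN(iPr)2, THF, −78 °C; then 6, −78 °C; AcOH quench
Reagents that add atoms: none
Why: Kinetic lithium ester enolate aldol addition, in which the aldehyde should react far faster than the methyl ketone and β-elimination of the PMB-oxide should be slow at −78 °C; the two new stereocentres are mixed and are removed in steps 4 and 5.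

Step 4
Reactants: 8 methyl 3-hydroxy-2-{[(4-methoxybenzyl)oxy]methyl}-7-oxooctanoate
Product: 9 methyl 2-{[(4-methoxybenzyl)oxy]methyl}-3,7-dioxooctanoate
Conditions: Dess–Martin periodinane, CH2Cl2, 0 °C to rt
Reagents that add atoms: none
Why: Dess–Martin oxidation of the secondary alcohol to the β-keto ester under near-neutral conditions that spare the PMB ether and avoid retro-aldol cleavage.

Step 5
Reactants: 9 methyl 2-{[(4-methoxybenzyl)oxy]methyl}-3,7-dioxooctanoate
Product: 11 methyl (2Z)-2-{[(4-methoxybenzyl)oxy]methyl}-7-oxo-3-(trifluoromethanesulfonyloxy)oct-2-enoate, via chelated lithium enolate 10 (not isolated)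
Conditions: Tf2O, saturated aqueous LiOH, toluene, 5 °C
Reagents that add atoms: trifluoromethanesulfonic anhydride, O=S(=O)(OS(=O)(=O)C(F)(F)F)C(F)(F)F
Why: O-sulfonylation of the lithium-chelated, U-shaped β-keto ester enolate (stereoselective enol triflate synthesis under biphasic conditions) should place OTf cis to the ester (Z), and only the far more acidic 1,3-dicarbonyl is deprotonated, so the methyl ketone is untouched.

Step 6
Reactants: 11 methyl (2Z)-2-{[(4-methoxybenzyl)oxy]methyl}-7-oxo-3-(trifluoromethanesulfonyloxy)oct-2-enoate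
Product: 12 methyl (2Z)-2-{[(4-methoxybenzyl)oxy]methyl}-6-methylidene-7-oxo-3-(trifluoromethanesulfonyloxy)oct-2-enoate
Conditions: (CH2O)n, iPr2NH·CF3CO2H (1 equiv), CF3CO2H (10 mol %), THF, reflux
Reagents that add atoms: paraformaldehyde (as formaldehyde), C=O
Why: Mannich-type α-methylenation of a ketone by formaldehyde and a secondary ammonium salt, in which the more substituted enol should react under these acidic conditions, so that the CH2 flank (C10) and not the methyl group is methylenated while the acid-stable enol triflate survives.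

Step 7
Reactants: 13 (tert-butyldimethylsilyloxy)acetaldehyde; 14 ethyl 2-[bis(2,2,2-trifluoroethoxy)phosphoryl]propanoate
Product: 15 ethyl (2Z)-4-(tert-butyldimethylsilyloxy)-2-methylbut-2-enoate
Conditions: KN(SiMe3)2, 18-crown-6, THF, −78 °C
Reagents that add atoms: none
Why: Still–Gennari olefination, in which the bis(trifluoroethyl) phosphonate under dissociating conditions eliminates from the kinetic adduct and should give the (Z)-trisubstituted enoate that fixes the C4=C5 geometry.

Step 8
Reactants: 15 ethyl (2Z)-4-(tert-butyldimethylsilyloxy)-2-methylbut-2-enoate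
Product: 16 (2Z)-4-(tert-butyldimethylsilyloxy)-2-methylbut-2-en-1-ol
Conditions: iBu2AlH (2.2 equiv), CH2Cl2, −78 °C; work-up with water
Reagents that add atoms: none
Why: 1,2-Reduction of the enoate by the aluminium hydride to the allylic alcohol without change of the alkene geometry or loss of the silyl ether.

Step 9
Reactants: 16 (2Z)-4-(tert-butyldimethylsilyloxy)-2-methylbut-2-en-1-ol
Product: 17 (2Z)-4-(tert-butyldimethylsilyloxy)-2-methylbut-2-enal
Conditions: TEMPO (10 mol %), PhI(OAc)2, CH2Cl2, rt
Reagents that add atoms: none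
Why: Oxoammonium (TEMPO/PhI(OAc)2) oxidation of the allylic alcohol under non-basic conditions of the kind that convert nerol into neral without Z to E isomerisation.

Step 10
Reactants: 12 methyl (2Z)-2-{[(4-methoxybenzyl)oxy]methyl}-6-methylidene-7-oxo-3-(trifluoromethanesulfonyloxy)oct-2-enoate; 17 (2Z)-4-(tert-butyldimethylsilyloxy)-2-methylbut-2-enal
Product: 19 methyl (2Z,9S,10Z)-12-(tert-butyldimethylsilyloxy)-9-hydroxy-2-{[(4-methoxybenzyl)oxy]methyl}-10-methyl-6-methylidene-7-oxo-3-(trifluoromethanesulfonyloxy)dodeca-2,10-dienoate, via boron enolate 18 (not isolated)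
Conditions: (+)-Ipc2BCl, Et3N, Et2O, 0 °C; then 17, −78 to −20 °C; H2O2, MeOH, pH 7 buffer, 0 °C
Reagents that add atoms: none
Why: Paterson boron aldol, in which (+)-Ipc2BCl/Et3N enolises the only enolisable site (the methyl group) and the diisopinocampheylboron enolate should add through a cyclic transition state to the Si face of the aldehyde to give the 3S carbinol (C9 of the chain), the enol triflate, esters and silyl ether being inert.

Step 11
Reactants: 19 the (9S)-β-hydroxy ketone
Product: 20 methyl (2Z,7S,9S,10Z)-12-(tert-butyldimethylsilyloxy)-7,9-dihydroxy-2-{[(4-methoxybenzyl)oxy]methyl}-10-methyl-6-methylidene-3-(trifluoromethanesulfonyloxy)dodeca-2,10-dienoate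
Conditions: Me4NBH(OAc)3, MeCN/AcOH, −30 °C
Reagents that add atoms: none
Why: Evans–Saksena reduction, in which the C3 hydroxyl exchanges onto boron and delivers hydride intramolecularly through a chair transition state to the C1 ketone (1,2-reduction of the enone), which should set C1 anti to C3 (1S).

Step 12
Reactants: 20 the (7S,9S)-anti-diol
Product: 21 methyl (2Z,7S,9S,10Z)-7,9-diacetoxy-12-(tert-butyldimethylsilyloxy)-2-{[(4-methoxybenzyl)oxy]methyl}-10-methyl-6-methylidene-3-(trifluoromethanesulfonyloxy)dodeca-2,10-dienoate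
Conditions: Ac2O, pyridine, DMAP (cat.), CH2Cl2, 0 °C to rt
Reagents that add atoms: acetic anhydride, CC(=O)OC(C)=O
Why: Standard acylation of both secondary allylic alcohols installs the two acetates of the target with retention at C1 and C3.

Step 13
Reactants: 21 the diacetate silyl ether
Product: 22 methyl (2Z,7S,9S,10Z)-7,9-diacetoxy-12-hydroxy-2-{[(4-methoxybenzyl)oxy]methyl}-10-methyl-6-methylidene-3-(trifluoromethanesulfonyloxy)dodeca-2,10-dienoate
Conditions: HF·pyridine, pyridine, THF, 0 °C
Reagents that add atoms: none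
Why: Buffered fluoride cleavage of the primary allylic silyl ether, which should leave the acetates, the enol triflate and the PMB ether intact.

Step 14
Reactants: 22 the primary allylic alcohol
Product: 23 methyl (2Z,7S,9S,10Z)-7,9-diacetoxy-2-{[(4-methoxybenzyl)oxy]methyl}-10-methyl-6-methylidene-12-oxo-3-(trifluoromethanesulfonyloxy)dodeca-2,10-dienoate
Conditions: TEMPO (10 mol %), PhI(OAc)2, CH2Cl2, rt
Reagents that add atoms: none
Why: Oxoammonium oxidation of the only free alcohol gives the (Z)-enal (C6 aldehyde) without base, so that neither Z to E isomerisation nor loss of acetate is expected.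

Step 15
Reactants: 23 the (Z)-enal enol triflate
Product: 26 (1S,3S,6R,4Z)-1,3-diacetoxy-13-[(4-methoxybenzyl)oxy]germacra-4,7(11),10(14)-trien-12,6-olide, via alkenylchromium species 24 (not isolated), via chromium alkoxide 25 (not isolated)
Conditions: CrCl2 (4 equiv), L* (4.4 equiv), Et3N (4.4 equiv), NiCl2 (10 mol %), THF, rt; 23 added over 12 h (final 2 mM)
Reagents that add atoms: none
Why: Zerovalent nickel, generated from NiCl2 by CrCl2, inserts into the activated C7–OTf bond and transmetalates to chromium, and the resulting alkenylchromium (trivalent) adds 1,2 to the C6 aldehyde; the closest known reaction types are Nozaki–Hiyama–Kishi macrocyclisations and the additions of (Z)-β-halo- or β-triflyloxy-enoates to aldehydes that give butenolides in one operation. The C6–C7 bond closes the ten-membered carbocycle by a 10-exo-trig carbonyl addition, and the chromium alkoxide at O6 then closes the butenolide by a 5-exo-trig acyl substitution on the methyl ester (loss of methoxide), which the Z geometry of the enol triflate makes possible by holding C12 cis to C7. C6 is the only new stereocentre: it is to be controlled by the chiral oxazoline–sulfonamide ligand on chromium (reagent control, as in asymmetric nickel/chromium couplings and macrocyclisations), chosen to deliver C7 to the Si face of the enal, while allylic 1,3-strain across the Z-C4=C5 bond keeps H3 in the alkene plane and so presents one defined conformer of the chain to the reagent. The step needs site selectivity (oxidative addition at the vinylogous-ester triflate and not at the allylic acetates, addition to the aldehyde and not to an ester), 1,2- rather than 1,4-addition to the enal (inherent to organochromium reagents), ring closure rather than oligomerisation (slow addition to high dilution) and retention of both alkene geometries (no acid or strong base is present and alkenyl–metal exchange proceeds with retention). The existing centres C1 and C3 are remote from every reacting atom and are not at risk.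

Step 16
Reactants: 26 the macrocyclic butenolide PMB ether
Product: 27 (1S,3S,6R,4Z)-1,3-diacetoxy-13-hydroxygermacra-4,7(11),10(14)-trien-12,6-olide (target)
Conditions: DDQ, CH2Cl2/pH 7 buffer, 0 °C
Reagents that add atoms: none
Why: Oxidative cleavage of the PMB ether by DDQ (hydride abstraction, then hydrolysis of the oxocarbenium ion) should free the C13 hydroxyl while the acetates, the butenolide and the three alkenes are inert.

**Compound list**

1 | 4-methoxybenzyl alcohol | COc1ccc(CO)cc1 | starting material
2 | methyl acrylate | C=CC(=O)OC | starting material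
3 | methyl 3-[(4-methoxybenzyl)oxy]propanoate | COC(=O)CCOCc1ccc(OC)cc1 | intermediate
4 | 1-methylcyclopentene | CC1=CCCC1 | starting material
5 | 1-methyl-6,7,8-trioxabicyclo[3.2.1]octane (racemic secondary ozonide of 4) | CC12CCCC(OO1)O2 | intermediate (not isolated)
6 | 5-oxohexanal | CC(=O)CCCC=O | intermediate
7 | lithium enolate of 3 (geometry not defined) | COC(O[Li])=CCOCc1ccc(OC)cc1 | intermediate (not isolated)
8 | methyl 3-hydroxy-2-{[(4-methoxybenzyl)oxy]methyl}-7-oxooctanoate (mixture of diastereomers) | COC(=O)C(COCc1ccc(OC)cc1)C(O)CCCC(C)=O | intermediate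
9 | methyl 2-{[(4-methoxybenzyl)oxy]methyl}-3,7-dioxooctanoate (racemic) | COC(=O)C(COCc1ccc(OC)cc1)C(=O)CCCC(C)=O | intermediate
10 | chelated lithium (Z)-enolate of 9 (O–Li cis to the ester) | CC(=O)CCC/C(O[Li])=C(\COCc1ccc(OC)cc1)C(=O)OC | intermediate (not isolated)
11 | methyl (2Z)-2-{[(4-methoxybenzyl)oxy]methyl}-7-oxo-3-(trifluoromethanesulfonyloxy)oct-2-enoate | CC(=O)CCC/C(OS(=O)(=O)C(F)(F)F)=C(\COCc1ccc(OC)cc1)C(=O)OC | intermediate
12 | methyl (2Z)-2-{[(4-methoxybenzyl)oxy]methyl}-6-methylidene-7-oxo-3-(trifluoromethanesulfonyloxy)oct-2-enoate | CC(=O)C(=C)CC/C(OS(=O)(=O)C(F)(F)F)=C(\COCc1ccc(OC)cc1)C(=O)OC | intermediate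
13 | (tert-butyldimethylsilyloxy)acetaldehyde | CC(C)(C)[Si](C)(C)OCC=O | starting material
14 | ethyl 2-[bis(2,2,2-trifluoroethoxy)phosphoryl]propanoate | CCOC(=O)C(C)P(=O)(OCC(F)(F)F)OCC(F)(F)F | starting material
15 | ethyl (2Z)-4-(tert-butyldimethylsilyloxy)-2-methylbut-2-enoate | CCOC(=O)/C(C)=C\CO[Si](C)(C)C(C)(C)C | intermediate
16 | (2Z)-4-(tert-butyldimethylsilyloxy)-2-methylbut-2-en-1-ol | OC/C(C)=C\CO[Si](C)(C)C(C)(C)C | intermediate
17 | (2Z)-4-(tert-butyldimethylsilyloxy)-2-methylbut-2-enal | O=C/C(C)=C\CO[Si](C)(C)C(C)(C)C | intermediate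
18 | diisopinocampheylboron enolate of 12 (O–B on C1, C1=C2 enol) | C=C(OB([C@H]1C[C@H]2C[C@@H]([C@@H]1C)C2(C)C)[C@H]1C[C@H]2C[C@@H]([C@@H]1C)C2(C)C)C(=C)CC/C(OS(=O)(=O)C(F)(F)F)=C(\COCc1ccc(OC)cc1)C(=O)OC | intermediate (not isolated)
19 | methyl (2Z,9S,10Z)-12-(tert-butyldimethylsilyloxy)-9-hydroxy-2-{[(4-methoxybenzyl)oxy]methyl}-10-methyl-6-methylidene-7-oxo-3-(trifluoromethanesulfonyloxy)dodeca-2,10-dienoate | CC(C)(C)[Si](C)(C)OC/C=C(/C)[C@@H](O)CC(=O)C(=C)CC/C(OS(=O)(=O)C(F)(F)F)=C(\COCc1ccc(OC)cc1)C(=O)OC | intermediate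
20 | methyl (2Z,7S,9S,10Z)-12-(tert-butyldimethylsilyloxy)-7,9-dihydroxy-2-{[(4-methoxybenzyl)oxy]methyl}-10-methyl-6-methylidene-3-(trifluoromethanesulfonyloxy)dodeca-2,10-dienoate | CC(C)(C)[Si](C)(C)OC/C=C(/C)[C@@H](O)C[C@H](O)C(=C)CC/C(OS(=O)(=O)C(F)(F)F)=C(\COCc1ccc(OC)cc1)C(=O)OC | intermediate
21 | methyl (2Z,7S,9S,10Z)-7,9-diacetoxy-12-(tert-butyldimethylsilyloxy)-2-{[(4-methoxybenzyl)oxy]methyl}-10-methyl-6-methylidene-3-(trifluoromethanesulfonyloxy)dodeca-2,10-dienoate | CC(C)(C)[Si](C)(C)OC/C=C(/C)[C@@H](OC(C)=O)C[C@H](OC(C)=O)C(=C)CC/C(OS(=O)(=O)C(F)(F)F)=C(\COCc1ccc(OC)cc1)C(=O)OC | intermediate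
22 | methyl (2Z,7S,9S,10Z)-7,9-diacetoxy-12-hydroxy-2-{[(4-methoxybenzyl)oxy]methyl}-10-methyl-6-methylidene-3-(trifluoromethanesulfonyloxy)dodeca-2,10-dienoate | OC/C=C(/C)[C@@H](OC(C)=O)C[C@H](OC(C)=O)C(=C)CC/C(OS(=O)(=O)C(F)(F)F)=C(\COCc1ccc(OC)cc1)C(=O)OC | intermediate
23 | methyl (2Z,7S,9S,10Z)-7,9-diacetoxy-2-{[(4-methoxybenzyl)oxy]methyl}-10-methyl-6-methylidene-12-oxo-3-(trifluoromethanesulfonyloxy)dodeca-2,10-dienoate | O=C/C=C(/C)[C@@H](OC(C)=O)C[C@H](OC(C)=O)C(=C)CC/C(OS(=O)(=O)C(F)(F)F)=C(\COCc1ccc(OC)cc1)C(=O)OC | intermediate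
24 | alkenylchromium species from 23 (chromium at C7 in place of OTf; drawn as the dichloride, sulfonamide ligand and solvent omitted) | O=C/C=C(/C)[C@@H](OC(C)=O)C[C@H](OC(C)=O)C(=C)CC/C([Cr](Cl)Cl)=C(\COCc1ccc(OC)cc1)C(=O)OC | intermediate (not isolated)
25 | chromium alkoxide of the macrocyclic (6R)-hydroxy ester (ten-membered ring closed, ester cis to C6; ligand omitted) | C=C1CC/C(=C(\COCc2ccc(OC)cc2)C(=O)OC)[C@H](O[Cr](Cl)Cl)/C=C(/C)[C@@H](OC(C)=O)C[C@@H]1OC(C)=O | intermediate (not isolated)
26 | (1S,3S,6R,4Z)-1,3-diacetoxy-13-[(4-methoxybenzyl)oxy]germacra-4,7(11),10(14)-trien-12,6-olide | C=C1CCC2=C(COCc3ccc(OC)cc3)C(=O)O[C@@H]2/C=C(/C)[C@@H](OC(C)=O)C[C@@H]1OC(C)=O | intermediate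
27 | (1S,3S,6R,4Z)-1,3-diacetoxy-13-hydroxygermacra-4,7(11),10(14)-trien-12,6-olide | C=C1CCC2=C(CO)C(=O)O[C@@H]2/C=C(/C)[C@@H](OC(C)=O)C[C@@H]1OC(C)=O | target

**Step count**

Total: 16 steps. Longest linear sequence: 12 steps (1, 3, 4, 5, 6, 10–16; the path that starts at step 2 is equally long).

**Steps most likely to fail**

Step 15. The hindered tetrasubstituted alkenylchromium may be protonated before it reaches the aldehyde. The chain may oligomerise instead of closing a strained ten-membered ring. Zerovalent nickel may ionise an allylic acetate. The ligand may not override the conformational bias of the closing ring, so facial discrimination at C6 may be poor. Fallback (sets out from 23, returns at 26): the C6–C7 bond is made by an intramolecular Stille acylation, and C6 is set afterwards by reduction of a ring ketone. Aldehyde 23 is oxidised (NaClO2, NaH2PO4, 2-methylbut-2-ene) to the carboxylic acid F1. The enol triflate is exchanged for tin (Me3SnSnMe3, Pd(PPh3)4, LiCl, THF, 60 °C) to give the β-stannyl enoate acid F2. The acid is converted with 1-chloro-N,N,2-trimethylprop-1-en-1-amine into the acid chloride F3. This is cyclised at high dilution (Pd2(dba)3, tri(2-furyl)phosphine, toluene) to the macrocyclic 6-ketone F4. 1,2-Reduction (NaBH4, CeCl3, MeOH, −78 °C; hydride from the outer face of the ring) gives the macrocyclic hydroxy ester F5, which lactonises onto the cis ester to 26.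

Step 6. Methylenation may occur on the methyl side or twice, the enone may polymerise, and the enol triflate may slowly degrade at reflux. Fallback (sets out from 11, returns at 12): a regiodefined Mannich sequence. Ketone 11 is converted under equilibrating conditions (Me3SiOTf, Et3N, CH2Cl2, 0 °C to rt) into the more substituted trimethylsilyl enol ether F6. This reacts with dimethylmethyleneiminium iodide at C10 to give the Mannich base F7. Quaternisation (MeI) and mild base (NaHCO3) eliminate the amine to give 12.

Step 10. Enantiofacial control by the isopinocampheyl ligands may be incomplete with this cross-conjugated enolate and a Z-enal, which would erode the enantiomeric purity of everything downstream. Fallback (sets out from 12 and 17, returns at 20): stereocontrol is moved from the aldol to a reagent-controlled reduction followed by separation of diastereomers. The aldol is run with achiral (c-C6H11)2BCl/Et3N and gives 19 together with its (9R)-enantiomer F8. The C1 ketone of both is reduced with (R)-2-methyl-CBS-oxazaborolidine and catecholborane (toluene, −78 °C), which should give 1S in both series. The (7S,9S)-anti-diol 20 and the (7S,9R)-syn-diol F9 are diastereomers and are separated by chromatography; the route continues from 20.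

**Further compounds**

F1 | step 15 | (2Z,4S,6S,10Z)-4,6-diacetoxy-12-methoxy-11-{[(4-methoxybenzyl)oxy]methyl}-3-methyl-7-methylidene-12-oxo-10-(trifluoromethanesulfonyloxy)dodeca-2,10-dienoic acid | OC(=O)/C=C(/C)[C@@H](OC(C)=O)C[C@H](OC(C)=O)C(=C)CC/C(OS(=O)(=O)C(F)(F)F)=C(\COCc1ccc(OC)cc1)C(=O)OC
F2 | step 15 | (2Z,4S,6S,10Z)-4,6-diacetoxy-12-methoxy-11-{[(4-methoxybenzyl)oxy]methyl}-3-methyl-7-methylidene-12-oxo-10-(trimethylstannyl)dodeca-2,10-dienoic acid | OC(=O)/C=C(/C)[C@@H](OC(C)=O)C[C@H](OC(C)=O)C(=C)CC/C([Sn](C)(C)C)=C(\COCc1ccc(OC)cc1)C(=O)OC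
F3 | step 15 | acid chloride of F2 | ClC(=O)/C=C(/C)[C@@H](OC(C)=O)C[C@H](OC(C)=O)C(=C)CC/C([Sn](C)(C)C)=C(\COCc1ccc(OC)cc1)C(=O)OC
F4 | step 15 | macrocyclic 6-ketone (ten-membered ring; (1S,3S)-diacetate; exocyclic C7=C11 enoate with the ester cis to C6) | C=C1CC/C(=C(\COCc2ccc(OC)cc2)C(=O)OC)C(=O)/C=C(/C)[C@@H](OC(C)=O)C[C@@H]1OC(C)=O
F5 | step 15 | macrocyclic (6R)-hydroxy ester (free alcohol corresponding to 25) | C=C1CC/C(=C(\COCc2ccc(OC)cc2)C(=O)OC)[C@H](O)/C=C(/C)[C@@H](OC(C)=O)C[C@@H]1OC(C)=O
F6 | step 6 | trimethylsilyl enol ether of 11 at C1=C10 (E/Z mixture) | CC(O[Si](C)(C)C)=CCC/C(OS(=O)(=O)C(F)(F)F)=C(\COCc1ccc(OC)cc1)C(=O)OC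
F7 | step 6 | methyl (2Z)-6-[(dimethylamino)methyl]-2-{[(4-methoxybenzyl)oxy]methyl}-7-oxo-3-(trifluoromethanesulfonyloxy)oct-2-enoate (racemic Mannich base) | CC(=O)C(CN(C)C)CC/C(OS(=O)(=O)C(F)(F)F)=C(\COCc1ccc(OC)cc1)C(=O)OC
F8 | step 10 | (9R)-enantiomer of 19 | CC(C)(C)[Si](C)(C)OC/C=C(/C)[C@H](O)CC(=O)C(=C)CC/C(OS(=O)(=O)C(F)(F)F)=C(\COCc1ccc(OC)cc1)C(=O)OC
F9 | step 10 | (7S,9R)-syn-diol (C9 epimer of 20) | CC(C)(C)[Si](C)(C)OC/C=C(/C)[C@H](O)C[C@H](O)C(=C)CC/C(OS(=O)(=O)C(F)(F)F)=C(\COCc1ccc(OC)cc1)C(=O)OC
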